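**Plan**

- Ring atoms: O1, C2 (stereocentre carrying the (Z)-nonadec-10-enyl chain), C3 (CH2), C4 (C=O), C5 (=CH), C6 (C–CH3). The retrosynthesis cuts C4–C5 and C2–C3 together. This releases C3–C4 as a ketene (silylketene 9) and C5=C6(CH3)–O1–C2 as an O-isopropenyl oxocarbenium ion.
- The enabling feature is the cyclic vinylogous ester O1–C6=C5–C4=O next to the O-bearing sp3 carbon C2. C5 is an enol-ether carbon, C2 is an acetal-level carbon on the same oxygen, and a ketene is nucleophilic at CH2 and electrophilic at C=O.
- The oxocarbenium precursor 7 (α-pivaloyloxy isopropenyl ether) goes back to the mixed acylal 6, the 1-chloroalkyl pivalate 4 and (Z)-icos-11-enal 2. C5 comes from a titanium methylidene; C6 and its methyl come from acetate.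
- Forward: the chain aldehyde is made first, then acylal, then enol ether, and the single ring closes in step 6. The pivaloyl and silyl helpers leave in that same step; no protecting groups are used.
- Stereochemistry: the Z-alkene is bought with alcohol 1. The only stereocentre (C2, R) is set in step 6 by a chiral counteranion.

Key step: step 6

Remark: the sense of induction of the chiral anion cannot be fixed on paper. The catalyst antipode meant is the one that leaves the Si face of the oxocarbenium carbon open, which corresponds to the (R) centre.

**Route**

Step 1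
Reactants: 1 (Z)-icos-11-en-1-ol
Product: 2 (Z)-icos-11-enal
Conditions: TEMPO (10 mol %), PhI(OAc)2 (1.1 equiv), CH2Cl2, rt
Reagents that add atoms: none
Why: Oxoammonium (TEMPO) oxidation with PhI(OAc)2 as terminal oxidant should stop at the aldehyde and leave the isolated Z-alkene untouched.

Step 2
Reactants: 2 (Z)-icos-11-enal; 3 pivaloyl chloride
Product: 4 (Z)-1-chloroicos-11-en-1-yl pivalate (racemic)
Conditions: ZnCl2 (2 mol %), CH2Cl2, −10 °C → rt
Reagents that add atoms: none
Why: ZnCl2-catalysed addition of an acyl chloride across an aldehyde C=O is the standard entry to 1-chloroalkyl esters; the new centre is racemic and is flattened again in step 6.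

Step 3
Reactants: 4 (Z)-1-chloroicos-11-en-1-yl pivalate; 5 cesium acetate
Product: 6 (Z)-1-acetoxyicos-11-en-1-yl pivalate (racemic mixed acylal)
Conditions: CsOAc (1.5 equiv), Bu4NI (10 mol %), MeCN, 40 °C
Reagents that add atoms: none
Why: Carboxylate displacement on a 1-chloroalkyl ester (acyloxyalkyl ester synthesis with in situ Finkelstein activation) should give the mixed acylal; the centre stays racemic.

Step 4
Reactants: 6 (Z)-1-acetoxyicos-11-en-1-yl pivalate
Product: 7 (Z)-1-(prop-1-en-2-yloxy)icos-11-en-1-yl pivalate (racemic)
Conditions: Cp2TiMe2 (1.5 equiv), toluene/THF, 65 °C, dark; filtration through basic alumina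
Reagents that add atoms: dimethyltitanocene Cp2TiMe2, [CH3-].[CH3-].c1cc[cH-]c1.c1cc[cH-]c1.[Ti+4]
Why: Petasis methylenation via Cp2Ti=CH2 converts an ester C=O into an enol ether under non-acidic conditions, as for the acetal-type esters used as Petasis–Ferrier substrates, and should take the unhindered acetate in preference to the pivalate carbonyl shielded by its tert-butyl group.

Step 5
Reactants: 8 (trimethylsilyl)acetic acid
Product: 9 (trimethylsilyl)ketene
Conditions: DCC (1.0 equiv), Et3N (cat.), Et2O, 0 °C → rt; distillation
Reagents that add atoms: none
Why: Carbodiimide dehydration of the silylacetic acid should give the silylketene, which silicon stabilises against dimerisation so that it can be distilled and stored.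

Step 6
Reactants: 7 (Z)-1-(prop-1-en-2-yloxy)icos-11-en-1-yl pivalate; 9 (trimethylsilyl)ketene
Product: 12 (R)-6-methyl-2-[(Z)-nonadec-10-en-1-yl]-2,3-dihydro-4H-pyran-4-one, via O-isopropenyl oxocarbenium ion 10 (not isolated), via 3-trimethylsilyl dihydropyranone 11 (not isolated)
Conditions: chiral imidodiphosphorimidate Brønsted acid (BINOL-derived, N-triflyl; 5 mol %), 9 (2.0 equiv), toluene, −78 °C, slow addition of 7; Et3N quench at −78 °C, then pH 7 buffer
Reagents that add atoms: none
Why: Proposed new method: the acid is silylated in the flask by 9, the resulting silylium ion pair abstracts pivalate from 7 to give oxocarbenium ion 10 paired with the chiral anion, the silylketene adds through its CH carbon to the oxocarbenium carbon (bond C2–C3), the β-silyl acylium so formed is captured by the CH2 terminus of the isopropenyl ether (bond C4–C5), and proton loss from C5 followed by protodesilylation of α-silyl ketone 11 by the regenerated acid should give 12 and return the silylium catalyst. The closest known reaction types are the Lewis acid-promoted insertion of ketenes into acetals, the Lewis acid-catalysed silylketene–aldehyde [2+2] cycloaddition, the C-acylation of enol ethers and chiral-counteranion-directed silylium catalysis of additions to oxocarbenium ions; the step merges them into a cationic formal [4+2] (oxa-Povarov-type) of a 2-oxonia-diene with a ketene. The dihydropyranone ring closes by a 6-(enolendo)-exo-dig acylation at the acylium carbon. The C2 centre is set in the first bond formation, where the confined chiral anion is to shield the Re face of the oxocarbenium carbon so that the ketene enters on the Si face and gives the (R) configuration. The step needs ionisation by loss of pivalate and not of the enolate (a Ferrier-type 1,3-shift), which the leaving-group ability of the silylated carboxylate and the instability of an acyloxycarbenium ion secure. It also needs the ketene to outrun the enol ether of a second molecule of 7, which slow addition of 7 into excess 9 at −78 °C and the electron-poor acetal carbon on the enol-ether oxygen secure.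

**Compound list**

1 | (Z)-icos-11-en-1-ol | CCCCCCCC/C=C\CCCCCCCCCCO | starting material
2 | (Z)-icos-11-enal | CCCCCCCC/C=C\CCCCCCCCCC=O | intermediate
3 | pivaloyl chloride | CC(C)(C)C(=O)Cl | starting material
4 | (Z)-1-chloroicos-11-en-1-yl pivalate (racemic) | CCCCCCCC/C=C\CCCCCCCCCC(Cl)OC(=O)C(C)(C)C | intermediate
5 | cesium acetate | CC(=O)[O-].[Cs+] | starting material
6 | (Z)-1-acetoxyicos-11-en-1-yl pivalate (racemic) | CCCCCCCC/C=C\CCCCCCCCCC(OC(C)=O)OC(=O)C(C)(C)C | intermediate
7 | (Z)-1-(prop-1-en-2-yloxy)icos-11-en-1-yl pivalate (racemic) | CCCCCCCC/C=C\CCCCCCCCCC(OC(C)=C)OC(=O)C(C)(C)C | intermediate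
8 | (trimethylsilyl)acetic acid | C[Si](C)(C)CC(=O)O | starting material
9 | (trimethylsilyl)ketene | C[Si](C)(C)C=C=O | intermediate
10 | [(Z)-icos-11-en-1-ylidene](prop-1-en-2-yl)oxonium (ion pair with the catalyst anion) | CCCCCCCC/C=C\CCCCCCCCCC=[O+]C(C)=C | intermediate (not isolated)
11 | (2R)-6-methyl-2-[(Z)-nonadec-10-en-1-yl]-3-(trimethylsilyl)-2,3-dihydro-4H-pyran-4-one (C3 epimers) | CCCCCCCC/C=C\CCCCCCCCC[C@@H]1C([Si](C)(C)C)C(=O)C=C(C)O1 | intermediate (not isolated)
12 | (R)-6-methyl-2-[(Z)-nonadec-10-en-1-yl]-2,3-dihydro-4H-pyran-4-one | CCCCCCCC/C=C\CCCCCCCCC[C@@H]1CC(=O)C=C(C)O1 | target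

**Count**

Total steps: 6. Longest linear sequence: 5 steps (steps 1, 2, 3, 4 and 6; step 5 is a one-step side branch).

**Steps most likely to fail**

Step 6 (Proposed new method). Three processes may defeat it. The oxocarbenium ion may be captured by the enol ether of a second substrate molecule, or lose a proton, before the ketene adds. The anion may discriminate the two faces poorly. The silylium catalyst may be held back by the carbonyl oxygen of the product, and warming before the quench may erode the centre by ring opening of a transient 2H-pyran enol. The fallback uses known chemistry, sets out from 2 and comes back at 12. Commercial (E)-4-methoxypent-3-en-2-one is silylated (TMSOTf, Et3N, Et2O, 0 °C) to (E)-4-methoxy-2-(trimethylsilyloxy)penta-1,3-diene F1. A catalytic asymmetric Mukaiyama aldol addition (hetero-Diels–Alder manifold) of F1 to 2 follows, with Ti(OiPr)4 and the BINOL antipode that directs the diene terminus to the Si face of the aldehyde (4 Å sieves, Et2O, −20 °C). It should give (2E,6R,16Z)-2-methoxy-6-(trimethylsilyloxy)pentacosa-2,16-dien-4-one F2. Trifluoroacetic acid in CH2Cl2 at 0 °C should then remove the silyl group and close the ring by conjugate addition–elimination of methanol to give 12.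

Step 4. The titanium methylidene may discriminate incompletely between the acetate and pivalate carbonyls (over-methylenation), and the enol ether may be lost to acid on purification. The fallback removes the second ester. It sets out from 2 and comes back at 10. Addition of 1-acetylbenzotriazole across the aldehyde (K2CO3 cat., THF, rt) should give (Z)-1-(1H-benzotriazol-1-yl)icos-11-en-1-yl acetate F3. Methylenation of its only ester carbonyl with Cp2TiMe2 should give 1-[(Z)-1-(prop-1-en-2-yloxy)icos-11-en-1-yl]-1H-benzotriazole F4. Under the silylium conditions of step 6 (higher catalyst loading, because the silylated benzotriazole is a competing Lewis base) F4 should ionise by loss of benzotriazole to the same oxocarbenium ion 10.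

Step 3. Elimination of HCl to an enol ester and acyl exchange (scrambling to symmetrical acylals) may compete with substitution. The fallback avoids the substitution. It sets out from 2 and comes back at 10. Acetic anhydride with FeCl3 (5 mol %) should add across the aldehyde to give (Z)-icos-11-ene-1,1-diyl diacetate F5. Methylenation with a deficit of Cp2TiMe2 (1.0 equiv, stopped at partial conversion, F5 recovered and recycled) should give (Z)-1-(prop-1-en-2-yloxy)icos-11-en-1-yl acetate F6. In step 6, F6 should ionise by loss of acetate to 10.

**Further compounds**

F1 | step 6 | (E)-4-methoxy-2-(trimethylsilyloxy)penta-1,3-diene | C=C(O[Si](C)(C)C)/C=C(\C)OC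
F2 | step 6 | (2E,6R,16Z)-2-methoxy-6-(trimethylsilyloxy)pentacosa-2,16-dien-4-one | CCCCCCCC/C=C\CCCCCCCCC[C@@H](O[Si](C)(C)C)CC(=O)/C=C(\C)OC
F3 | step 4 | (Z)-1-(1H-benzotriazol-1-yl)icos-11-en-1-yl acetate (racemic) | CCCCCCCC/C=C\CCCCCCCCCC(OC(C)=O)n1nnc2ccccc12
F4 | step 4 | 1-[(Z)-1-(prop-1-en-2-yloxy)icos-11-en-1-yl]-1H-benzotriazole (racemic) | CCCCCCCC/C=C\CCCCCCCCCC(OC(C)=C)n1nnc2ccccc12
F5 | step 3 | (Z)-icos-11-ene-1,1-diyl diacetate | CCCCCCCC/C=C\CCCCCCCCCC(OC(C)=O)OC(C)=O
F6 | step 3 | (Z)-1-(prop-1-en-2-yloxy)icos-11-en-1-yl acetate (racemic) | CCCCCCCC/C=C\CCCCCCCCCC(OC(C)=C)OC(C)=O
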